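**Retrosynthetic overview**

1. Numbering: the ten-membered ring runs C6 (lactone carbinol), C7 (carries C11 with the C12 carbonyl and the C13 methylene), C8 (acyloxy), C9=C10(Me), C1, C2 (OH), C3=C4(Me), C5 (OH). The strategy rests on the array C9=C10–C8(O)–C7–C11=C13, a homoallylic alcohol whose carbinol carbon is allylic: this is the retron of a [2,3]-Wittig shift of a C8–O–C13 bis-allylic ether, and the shift frees the very oxygen that bears the 2-methylbutanoate.
2. Disconnections, backwards: desilylation; γ-lactone (oxidation of C12, closure on O6); C8 ester; C7–C8 by [2,3]-Wittig ring contraction of a 13-membered ether; O–C13 by intramolecular Williamson etherification.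
3. Seco chain: C7=C11 by cross-metathesis with a 2-(silyloxymethyl)acrylate; C5–C6 by syn alkoxyallylboration of a (Z)-enal; C3=C4 by Z-selective olefination locked as a butenolide; C2–O by proline-catalysed α-aminoxylation; C8 to C3 from nerol.
4. Ring order: butenolide (temporary, fixes C3=C4, then opened), 13-membered ether, 10-membered carbocycle by contraction, γ-lactone last.

Key step: step 20

Remarks on the chemistry (assumptions):
- (R)-2-Methylbutanoic acid is taken as a purchasable single enantiomer.
- The C12 oxygen is carried as a TBS ether and not as an acetal: an allyl methoxymethyl ether is lithiated by alkyllithiums (the reaction used in step 12), so a C12 acetal would compete with C8 in the key step.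
- For the alkoxyallylboration the (+)-α-pinene-derived borane (−)-Ipc2BOMe (Ipc = isopinocampheyl) is chosen, its sense of allyl transfer corresponding to the 5R,6R pair.

**Route**

Step 1
Reactants: 1 nerol
Product: 2 neryl 4-methoxybenzyl ether
Conditions: NaH, PMBCl, Bu4NI (cat.), THF, 0 °C → rt
Reagents that add atoms: 4-methoxybenzyl chloride, COc1ccc(CCl)cc1
Why: Williamson etherification of the primary allylic alkoxide installs a PMB ether that tolerates the base, hydride and organolithium steps ahead and can later be removed oxidatively without touching silyl ethers or the acetal.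

Step 2
Reactants: 2 neryl 4-methoxybenzyl ether
Product: 3 (6Z)-3-bromo-8-(4-methoxybenzyloxy)-2,6-dimethyloct-6-en-2-ol (racemic at C3)
Conditions: NBS, THF/H2O, 0 °C
Reagents that add atoms: N-bromosuccinimide, O=C1CCC(=O)N1Br; water, O
Why: Bromohydrin formation (bromonium ion opened by water at the tertiary carbon) should take place at the remote, more electron-rich trisubstituted alkene because the other one is deactivated by its allylic ether oxygen; the new C–Br centre is racemic and is excised in step 4.

Step 3
Reactants: 3 bromohydrin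
Product: 4 2,2-dimethyl-3-[(3Z)-5-(4-methoxybenzyloxy)-3-methylpent-3-enyl]oxirane (racemic)
Conditions: K2CO3, MeOH, rt
Reagents that add atoms: none
Why: Intramolecular SN2 displacement of bromide by the tertiary alkoxide closes the epoxide.

Step 4
Reactants: 4 epoxide
Product: 6 (4Z)-6-(4-methoxybenzyloxy)-4-methylhex-4-enal (C8 to C3 of the target), via glycol 5 (not isolated)
Conditions: H5IO6, THF/H2O, 0 °C → rt
Reagents that add atoms: none
Why: Acidic hydrolysis of the epoxide to the glycol followed by periodate glycol cleavage (Malaprade reaction) removes the three-carbon end as acetone and leaves the Z alkene and the PMB ether intact.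

Step 5
Reactants: 6 (4Z)-6-(4-methoxybenzyloxy)-4-methylhex-4-enal; 7 ethyl 2-[bis(2,2,2-trifluoroethoxy)phosphoryl]propanoate
Product: 9 ethyl (2Z,4S,6Z)-8-(4-methoxybenzyloxy)-2,6-dimethyl-4-(phenylaminooxy)octa-2,6-dienoate, via aminoxy aldehyde 8 (not isolated)
Conditions: PhNO, D-proline (20 mol %), MeCN, −20 °C; crude 8 then added to 7, KN(SiMe3)2, 18-crown-6, THF, −78 °C
Reagents that add atoms: nitrosobenzene, O=Nc1ccccc1
Why: The D-proline enamine of 6 undergoes O-selective nitroso aldol reaction (α-aminoxylation) on the face to which the carboxylic acid delivers PhNO, which sets C2 as S (L-proline is known to give the R series), and the configurationally fragile aldehyde 8 is trapped at −78 °C by a Still–Gennari olefination whose trifluoroethyl phosphonate gives the Z trisubstituted enoate under kinetic control.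

Step 6
Reactants: 9 anilinooxy (Z)-enoate
Product: 11 (5S)-5-[(2Z)-4-(4-methoxybenzyloxy)-2-methylbut-2-enyl]-3-methylfuran-2(5H)-one, via hydroxy enoate 10 (not isolated)
Conditions: Zn, AcOH, EtOH, rt; then PPTS (cat.), toluene, 60 °C
Reagents that add atoms: none
Why: Zinc in acetic acid cleaves the weak N–O bond reductively and the freed C2 hydroxyl, held cis to the ester by the Z alkene, lactonises to the butenolide, which locks the C3=C4 geometry and leaves any E enoate behind as an open-chain hydroxy ester.

Step 7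
Reactants: 11 butenolide
Product: 12 (2Z,4S,6Z)-8-(4-methoxybenzyloxy)-2,6-dimethylocta-2,6-diene-1,4-diol
Conditions: iBu2AlH (4 equiv), CH2Cl2, −78 → 0 °C; aq potassium sodium tartrate
Reagents that add atoms: none
Why: Excess iBu2AlH reduces the lactone through the lactol to the diol without touching the ring alkene, so the cis relation of C2 and C5 across C3=C4 is carried over as the Z enediol.

Step 8
Reactants: 12 (Z)-enediol
Product: 13 bis-TBS ether of 12
Conditions: TBSCl, imidazole, DMF, rt
Reagents that add atoms: tert-butyldimethylsilyl chloride, CC(C)(C)[Si](C)(C)Cl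
Why: Standard silylation of both hydroxyls (silyl chloride activated by imidazole) prepares the differentiation of the primary from the secondary position.

Step 9
Reactants: 13 bis-TBS ether
Product: 14 (2Z,4S,6Z)-4-(tert-butyldimethylsilyloxy)-8-(4-methoxybenzyloxy)-2,6-dimethylocta-2,6-dien-1-ol
Conditions: HF·pyridine, pyridine, THF, 0 °C
Reagents that add atoms: none
Why: Buffered HF cleaves the less hindered primary allylic silyl ether much faster than the secondary one, which frees only the C5 hydroxyl.

Step 10
Reactants: 14 primary allylic alcohol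
Product: 15 (2Z,4S,6Z)-4-(tert-butyldimethylsilyloxy)-8-(4-methoxybenzyloxy)-2,6-dimethylocta-2,6-dienal (C5 aldehyde)
Conditions: Dess–Martin periodinane, NaHCO3, CH2Cl2, 0 °C
Reagents that add atoms: none
Why: Buffered Dess–Martin oxidation converts the primary allylic alcohol into the enal under neutral conditions at 0 °C, which should preserve the Z geometry and the C2 stereocentre.

Step 11
Reactants: 16 allyl alcohol
Product: 17 allyl methoxymethyl ether
Conditions: MOMCl, iPr2NEt, CH2Cl2, 0 °C → rt
Reagents that add atoms: chloromethyl methyl ether, COCCl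
Why: O-Alkylation of allyl alcohol with the oxocarbenium-type electrophile MOMCl gives the acetal ether whose chelating oxygen directs the α-lithiation of step 12.

Step 12
Reactants: 15 (Z)-enal; 17 allyl methoxymethyl ether
Product: 21 (3R,4R,5Z,7S,9Z)-7-(tert-butyldimethylsilyloxy)-3-(methoxymethoxy)-11-(4-methoxybenzyloxy)-5,9-dimethylundeca-1,5,9-trien-4-ol (C5-OH free; C6-OMOM), via alkoxyallyllithium 18 (not isolated), via alkoxyallylborane 19 (not isolated), via borinate 20 (not isolated)
Conditions: 17, s-BuLi, THF, −78 °C; (−)-Ipc2BOMe; BF3·OEt2; then 15, −78 °C; NaOH, H2O2, 0 °C → rt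
Reagents that add atoms: none
Why: α-Lithiation of 17 gives the chelated Z alkoxyallyl anion 18, boron takes the γ carbon to give the Z γ-alkoxyallylborane 19, and its addition to the aldehyde through a chair Zimmerman–Traxler transition state (Brown alkoxyallylboration) translates the Z geometry into the syn C5/C6 relationship while the isopinocampheyl groups select the aldehyde face, setting 5R and 6R under reagent control before oxidative work-up frees the alcohol from borinate 20.

Step 13
Reactants: 21 syn alkoxy alcohol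
Product: 22 C5 TBS ether of 21 (2,5-bis-OTBS; 6-OMOM; 8-OPMB; terminal vinyl)
Conditions: TBSOTf, 2,6-lutidine, CH2Cl2, −78 → 0 °C
Reagents that add atoms: tert-butyldimethylsilyl trifluoromethanesulfonate, CC(C)(C)[Si](C)(C)OS(=O)(=O)C(F)(F)F
Why: The hindered secondary allylic alcohol is silylated by the reactive silyl triflate with a non-nucleophilic base, completing the protection of the chain before metathesis.

Step 14
Reactants: 23 methyl 2-(hydroxymethyl)acrylate
Product: 24 methyl 2-[(tert-butyldimethylsilyloxy)methyl]acrylate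
Conditions: TBSCl, imidazole, CH2Cl2, 0 °C → rt
Reagents that add atoms: tert-butyldimethylsilyl chloride, CC(C)(C)[Si](C)(C)Cl
Why: Silylation of the primary hydroxyl gives an acrylate partner whose C12 oxygen carries a bulky, poorly coordinating group that will not assist α-lithiation in step 20.

Step 15
Reactants: 22 vinyl compound; 24 silyloxymethyl acrylate
Product: 25 methyl (2E,4R,5R,6Z,8S,10Z)-5,8-bis(tert-butyldimethylsilyloxy)-2-[(tert-butyldimethylsilyloxy)methyl]-4-(methoxymethoxy)-12-(4-methoxybenzyloxy)-6,10-dimethyldodeca-2,6,10-trienoate (carries C11, C12 and C13)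
Conditions: second-generation Hoveyda–Grubbs catalyst (10 mol %), 24 (5 equiv), toluene, 80 °C
Reagents that add atoms: none
Why: Olefin cross-metathesis between the monosubstituted alkene of 22 and the 1,1-disubstituted acrylate 24 (which does not homodimerise and is used in excess) should give the trisubstituted enoate with C6 trans to the ester, the thermodynamically preferred E isomer, while the two trisubstituted Z alkenes are too hindered to enter the catalytic cycle.

Step 16
Reactants: 25 (E)-enoate
Product: 26 C13 allylic alcohol (ester reduced to CH2OH trans to C6; C12 as CH2OTBS cis to C6)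
Conditions: iBu2AlH, CH2Cl2, −78 °C; aq potassium sodium tartrate
Reagents that add atoms: none
Why: iBu2AlH reduces the conjugated ester by 1,2-addition to the allylic alcohol at low temperature without affecting the silyl, acetal and PMB ethers or the alkene geometry.

Step 17
Reactants: 26 C13 allylic alcohol
Product: 28 C13 allylic chloride, via mesylate 27 (not isolated)
Conditions: MsCl, 2,4,6-collidine, LiCl, DMF, 0 °C
Reagents that add atoms: lithium chloride, [Li+].[Cl-]
Why: Mesylation and in situ SN2 displacement by chloride at the primary carbon at 0 °C give the allylic chloride without allylic transposition, so C13 stays trans to C6.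

Step 18
Reactants: 28 C13 allylic chloride
Product: 29 seco hydroxy allylic chloride (free C8-OH; C13-Cl)
Conditions: DDQ, CH2Cl2/pH 7 buffer, 0 °C
Reagents that add atoms: none
Why: DDQ oxidises the electron-rich benzylic ether (hydride abstraction, then hydrolysis of the oxocarbenium ion) and so frees the C8 hydroxyl while the allylic chloride, the silyl ethers and the MOM ether are inert.

Step 19
Reactants: 29 seco hydroxy allylic chloride
Product: 30 13-membered bis-allylic ether (C8–O–C13; 3Z and 9Z; C6 trans to C13 on C7=C11; 2S 5R 6R)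
Conditions: NaH, THF, 60 °C, slow addition of 29 (final 2 mM)
Reagents that add atoms: none
Why: Intramolecular Williamson etherification of the primary allylic alkoxide with the primary allylic chloride (SN2, slow addition at high dilution to suppress oligomers) closes the 13-membered ring, which is large enough to hold one E and two Z alkenes with little transannular strain.

Step 20
Reactants: 30 13-membered bis-allylic ether
Product: 32 ten-membered carbocycle with free C8-OH and exocyclic C11=C13 (2S 5R 6R 7S 8R; 2,5-bis-OTBS; 6-OMOM; 12-OTBS), via C8-lithio ether 31 (not isolated)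
Conditions: n-BuLi (3 equiv), THF/hexane, −78 → −25 °C; aq NH4Cl at −78 °C
Reagents that add atoms: none
Why: n-BuLi removes a proton from C8 (allylic to C9=C10 and α to the ring oxygen) to give 31, whose carbanion bonds to C7 through a five-membered envelope transition state made of C8, O, C13, C11 and C7 while the O–C13 bond breaks, a concerted suprafacial [2,3]-sigmatropic (Wittig) shift that leaves C11=C13 as the exocyclic methylene and C8–O as a lithium alkoxide. The closest known reaction type is the [2,3]-Wittig ring contraction of 13-membered diallylic ethers of the farnesyl series to ten-membered germacrane carbocycles, of which 30 is the neryl-type analogue. The cyclodecadiene is therefore not closed by an exo or endo cyclisation but by contraction of the 13-membered ether by three atoms, and the irreversible formation of the alkoxide pays for the strain of a medium ring holding two Z alkenes. C7 and C8 are set relative to each other by the alkene geometry (C6 trans to C13), which in the envelope with the C9 vinyl group exo gives the anti pair (H7 and H8 trans on the ring), and their absolute sense comes from C6, because A(1,3) strain with the C12 methylene keeps C6–H in the alkene plane so that C8, tethered through C5, adds to the face opposite the C6–OMOM bond (H6 and H7 trans). The step needs lithiation at C8 and not at C13 or C12: C8 is flanked by a CH= carbon and is the most accessible methylene, a C13 anion could rearrange only by bonding to the fully substituted C10 with formation of a quaternary centre, and the C12 methylene sits cis to the C6 branch under a bulky, non-chelating silyl ether.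

Step 21
Reactants: 32 ten-membered alcohol; 33 (R)-2-methylbutanoic acid
Product: 34 C8 (R)-2-methylbutanoate of 32
Conditions: DCC, DMAP, CH2Cl2, 0 °C → rt
Reagents that add atoms: none
Why: Steglich esterification (carbodiimide activation with acyl transfer through DMAP) acylates the only free hydroxyl, and the α-stereocentre of the simple α-alkyl acid is not expected to epimerise under these conditions.

Step 22
Reactants: 34 C8 ester
Product: 35 C6 alcohol (MOM removed; 2,5-bis-OTBS and 12-OTBS kept)
Conditions: Me2BBr, iPr2NEt (cat.), CH2Cl2, −78 °C; then THF/aq NaHCO3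
Reagents that add atoms: none
Why: Me2BBr complexes the acetal oxygen and bromide cleaves the MOM group to a bromomethyl ether that is hydrolysed on work-up, a cleavage that runs at −78 °C where TBS ethers, the ester and the allylic positions should be left alone; it is done before the C12 oxygen is freed so that no cyclic formal can form.

Step 23
Reactants: 35 C6 alcohol
Product: 36 2-methylene-1,4-diol (free C6-OH and C12-OH; 2,5-bis-OTBS)
Conditions: HF·pyridine, pyridine, THF, 0 °C
Reagents that add atoms: none
Why: Buffered HF again removes the primary allylic silyl ether selectively, leaving the two secondary allylic silyl ethers at C2 and C5 to shield these alcohols from the oxidation that follows.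

Step 24
Reactants: 36 2-methylene-1,4-diol
Product: 39 bis-TBS α-methylene γ-lactone, via hydroxy enal 37 (not isolated), via lactol 38 (not isolated)
Conditions: TEMPO (20 mol %), PhI(OAc)2 (2.5 equiv), CH2Cl2, rt
Reagents that add atoms: none
Why: The oxoammonium salt generated from TEMPO oxidises the primary allylic alcohol to enal 37, the C6 hydroxyl adds to give the five-membered lactol 38 and a second oxidation gives the α-methylene γ-lactone, trans-fused because C6 and C7 are already set, while the silyl-protected secondary alcohols cannot react.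

Step 25
Reactants: 39 bis-TBS lactone
Product: 40 target CNP0176600.1
Conditions: HF·pyridine, pyridine, THF, 0 °C → rt
Reagents that add atoms: none
Why: Fluoride cleaves both secondary silyl ethers under buffered, weakly acidic conditions that spare the α-methylene lactone, the ester and the allylic alcohols, giving the target.

**Compound list**

1 | nerol | CC(C)=CCC/C(C)=C\CO | starting material
2 | neryl 4-methoxybenzyl ether | CC(C)=CCC/C(C)=C\COCc1ccc(OC)cc1 | intermediate
3 | (6Z)-3-bromo-8-(4-methoxybenzyloxy)-2,6-dimethyloct-6-en-2-ol (racemic at C3) | CC(C)(O)C(Br)CC/C(C)=C\COCc1ccc(OC)cc1 | intermediate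
4 | 2,2-dimethyl-3-[(3Z)-5-(4-methoxybenzyloxy)-3-methylpent-3-enyl]oxirane (racemic) | CC1(C)OC1CC/C(C)=C\COCc1ccc(OC)cc1 | intermediate
5 | (6Z)-8-(4-methoxybenzyloxy)-2,6-dimethyloct-6-ene-2,3-diol | CC(C)(O)C(O)CC/C(C)=C\COCc1ccc(OC)cc1 | intermediate (not isolated)
6 | (4Z)-6-(4-methoxybenzyloxy)-4-methylhex-4-enal | COc1ccc(COC/C=C(/C)CCC=O)cc1 | intermediate
7 | ethyl 2-[bis(2,2,2-trifluoroethoxy)phosphoryl]propanoate | CCOC(=O)C(C)P(=O)(OCC(F)(F)F)OCC(F)(F)F | starting material
8 | (2S,4Z)-6-(4-methoxybenzyloxy)-4-methyl-2-(phenylaminooxy)hex-4-enal | COc1ccc(COC/C=C(/C)C[C@H](ONc2ccccc2)C=O)cc1 | intermediate (not isolated)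
9 | ethyl (2Z,4S,6Z)-8-(4-methoxybenzyloxy)-2,6-dimethyl-4-(phenylaminooxy)octa-2,6-dienoate | COc1ccc(COC/C=C(/C)C[C@H](ONc2ccccc2)/C=C(/C)C(=O)OCC)cc1 | intermediate
10 | ethyl (2Z,4S,6Z)-4-hydroxy-8-(4-methoxybenzyloxy)-2,6-dimethylocta-2,6-dienoate | COc1ccc(COC/C=C(/C)C[C@H](O)/C=C(/C)C(=O)OCC)cc1 | intermediate (not isolated)
11 | (5S)-5-[(2Z)-4-(4-methoxybenzyloxy)-2-methylbut-2-enyl]-3-methylfuran-2(5H)-one | COc1ccc(COC/C=C(/C)C[C@@H]2OC(=O)C(C)=C2)cc1 | intermediate
12 | (2Z,4S,6Z)-8-(4-methoxybenzyloxy)-2,6-dimethylocta-2,6-diene-1,4-diol | COc1ccc(COC/C=C(/C)C[C@H](O)/C=C(/C)CO)cc1 | intermediate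
13 | (2Z,4S,6Z)-1,4-bis(tert-butyldimethylsilyloxy)-8-(4-methoxybenzyloxy)-2,6-dimethylocta-2,6-diene | COc1ccc(COC/C=C(/C)C[C@H](O[Si](C)(C)C(C)(C)C)/C=C(/C)CO[Si](C)(C)C(C)(C)C)cc1 | intermediate
14 | (2Z,4S,6Z)-4-(tert-butyldimethylsilyloxy)-8-(4-methoxybenzyloxy)-2,6-dimethylocta-2,6-dien-1-ol | COc1ccc(COC/C=C(/C)C[C@H](O[Si](C)(C)C(C)(C)C)/C=C(/C)CO)cc1 | intermediate
15 | (2Z,4S,6Z)-4-(tert-butyldimethylsilyloxy)-8-(4-methoxybenzyloxy)-2,6-dimethylocta-2,6-dienal | COc1ccc(COC/C=C(/C)C[C@H](O[Si](C)(C)C(C)(C)C)/C=C(/C)C=O)cc1 | intermediate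
16 | allyl alcohol | C=CCO | starting material
17 | allyl methoxymethyl ether | C=CCOCOC | intermediate
18 | (Z)-3-(methoxymethoxy)allyllithium | COCO/C=C\C[Li] | intermediate (not isolated)
19 | (Z)-[3-(methoxymethoxy)allyl]diisopinocampheylborane (Ipc from (+)-α-pinene) | COCO/C=C\CB([C@@H]1C[C@@H]2C[C@@H](C2(C)C)[C@H]1C)[C@@H]1C[C@@H]2C[C@@H](C2(C)C)[C@H]1C | intermediate (not isolated)
20 | diisopinocampheylborinate of alcohol 21 | COc1ccc(COC/C=C(/C)C[C@H](O[Si](C)(C)C(C)(C)C)/C=C(/C)[C@@H](OB([C@@H]2C[C@@H]3C[C@@H](C3(C)C)[C@H]2C)[C@@H]2C[C@@H]3C[C@@H](C3(C)C)[C@H]2C)[C@H](OCOC)C=C)cc1 | intermediate (not isolated)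
21 | (3R,4R,5Z,7S,9Z)-7-(tert-butyldimethylsilyloxy)-3-(methoxymethoxy)-11-(4-methoxybenzyloxy)-5,9-dimethylundeca-1,5,9-trien-4-ol | COc1ccc(COC/C=C(/C)C[C@H](O[Si](C)(C)C(C)(C)C)/C=C(/C)[C@@H](O)[C@H](OCOC)C=C)cc1 | intermediate
22 | (3R,4R,5Z,7S,9Z)-4,7-bis(tert-butyldimethylsilyloxy)-3-(methoxymethoxy)-11-(4-methoxybenzyloxy)-5,9-dimethylundeca-1,5,9-triene | COc1ccc(COC/C=C(/C)C[C@H](O[Si](C)(C)C(C)(C)C)/C=C(/C)[C@@H](O[Si](C)(C)C(C)(C)C)[C@H](OCOC)C=C)cc1 | intermediate
23 | methyl 2-(hydroxymethyl)acrylate | C=C(CO)C(=O)OC | starting material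
24 | methyl 2-[(tert-butyldimethylsilyloxy)methyl]acrylate | C=C(CO[Si](C)(C)C(C)(C)C)C(=O)OC | intermediate
25 | methyl (2E,4R,5R,6Z,8S,10Z)-5,8-bis(tert-butyldimethylsilyloxy)-2-[(tert-butyldimethylsilyloxy)methyl]-4-(methoxymethoxy)-12-(4-methoxybenzyloxy)-6,10-dimethyldodeca-2,6,10-trienoate | COc1ccc(COC/C=C(/C)C[C@H](O[Si](C)(C)C(C)(C)C)/C=C(/C)[C@@H](O[Si](C)(C)C(C)(C)C)[C@H](OCOC)/C=C(\CO[Si](C)(C)C(C)(C)C)C(=O)OC)cc1 | intermediate
26 | C13 allylic alcohol of the seco chain (8-OPMB; 2,5-bis-OTBS; 6-OMOM; 12-OTBS; C6 trans to C13; 2S 5R 6R) | COc1ccc(COC/C=C(/C)C[C@H](O[Si](C)(C)C(C)(C)C)/C=C(/C)[C@@H](O[Si](C)(C)C(C)(C)C)[C@H](OCOC)/C=C(\CO[Si](C)(C)C(C)(C)C)CO)cc1 | intermediate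
27 | C13 methanesulfonate of 26 | COc1ccc(COC/C=C(/C)C[C@H](O[Si](C)(C)C(C)(C)C)/C=C(/C)[C@@H](O[Si](C)(C)C(C)(C)C)[C@H](OCOC)/C=C(\CO[Si](C)(C)C(C)(C)C)COS(C)(=O)=O)cc1 | intermediate (not isolated)
28 | C13 allylic chloride (8-OPMB) | COc1ccc(COC/C=C(/C)C[C@H](O[Si](C)(C)C(C)(C)C)/C=C(/C)[C@@H](O[Si](C)(C)C(C)(C)C)[C@H](OCOC)/C=C(\CO[Si](C)(C)C(C)(C)C)CCl)cc1 | intermediate
29 | seco hydroxy allylic chloride (free C8-OH; C13-Cl) | OC/C=C(/C)C[C@H](O[Si](C)(C)C(C)(C)C)/C=C(/C)[C@@H](O[Si](C)(C)C(C)(C)C)[C@H](OCOC)/C=C(\CO[Si](C)(C)C(C)(C)C)CCl | intermediate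
30 | 13-membered bis-allylic ether (C8–O–C13) | O1C/C=C(/C)C[C@H](O[Si](C)(C)C(C)(C)C)/C=C(/C)[C@@H](O[Si](C)(C)C(C)(C)C)[C@H](OCOC)/C=C(\CO[Si](C)(C)C(C)(C)C)C1 | intermediate
31 | C8-lithio derivative of ether 30 | O1C([Li])/C=C(/C)C[C@H](O[Si](C)(C)C(C)(C)C)/C=C(/C)[C@@H](O[Si](C)(C)C(C)(C)C)[C@H](OCOC)/C=C(\CO[Si](C)(C)C(C)(C)C)C1 | intermediate (not isolated)
32 | ten-membered carbocycle: free C8-OH; exocyclic C11=C13; 12-OTBS; 6-OMOM; 2,5-bis-OTBS (2S 5R 6R 7S 8R) | C=C(CO[Si](C)(C)C(C)(C)C)[C@H]1[C@H](O)/C=C(/C)C[C@H](O[Si](C)(C)C(C)(C)C)/C=C(/C)[C@@H](O[Si](C)(C)C(C)(C)C)[C@@H]1OCOC | intermediate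
33 | (R)-2-methylbutanoic acid | CC[C@@H](C)C(=O)O | starting material
34 | C8 (R)-2-methylbutanoate of 32 | C=C(CO[Si](C)(C)C(C)(C)C)[C@H]1[C@H](OC(=O)[C@H](C)CC)/C=C(/C)C[C@H](O[Si](C)(C)C(C)(C)C)/C=C(/C)[C@@H](O[Si](C)(C)C(C)(C)C)[C@@H]1OCOC | intermediate
35 | C6 alcohol (MOM removed; configuration unchanged) | C=C(CO[Si](C)(C)C(C)(C)C)[C@H]1[C@H](OC(=O)[C@H](C)CC)/C=C(/C)C[C@H](O[Si](C)(C)C(C)(C)C)/C=C(/C)[C@@H](O[Si](C)(C)C(C)(C)C)[C@@H]1O | intermediate
36 | 2-methylene-1,4-diol (free C6-OH and C12-OH) | C=C(CO)[C@H]1[C@H](OC(=O)[C@H](C)CC)/C=C(/C)C[C@H](O[Si](C)(C)C(C)(C)C)/C=C(/C)[C@@H](O[Si](C)(C)C(C)(C)C)[C@@H]1O | intermediate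
37 | C12 enal with free C6-OH | C=C(C=O)[C@H]1[C@H](OC(=O)[C@H](C)CC)/C=C(/C)C[C@H](O[Si](C)(C)C(C)(C)C)/C=C(/C)[C@@H](O[Si](C)(C)C(C)(C)C)[C@@H]1O | intermediate (not isolated)
38 | C12 lactol (anomeric mixture) | C=C1C(O)O[C@@H]2[C@@H]1[C@H](OC(=O)[C@H](C)CC)/C=C(/C)C[C@H](O[Si](C)(C)C(C)(C)C)/C=C(/C)[C@H]2O[Si](C)(C)C(C)(C)C | intermediate (not isolated)
39 | 2,5-bis-O-TBS α-methylene γ-lactone | C=C1C(=O)O[C@@H]2[C@@H]1[C@H](OC(=O)[C@H](C)CC)/C=C(/C)C[C@H](O[Si](C)(C)C(C)(C)C)/C=C(/C)[C@H]2O[Si](C)(C)C(C)(C)C | intermediate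
40 | CNP0176600.1 (2S 5R 6R 7S 8R; 8-O-(R)-2-methylbutanoyl; 3Z 9Z) | C=C1C(=O)O[C@@H]2[C@@H]1[C@H](OC(=O)[C@H](C)CC)/C=C(/C)C[C@H](O)/C=C(/C)[C@H]2O | target

**Step count and risks**

Total step count: 25 (steps 11 and 14 prepare the two small partners). Longest linear sequence: 23 steps from nerol (steps 1–10, 12, 13, 15–25).

Steps most likely to fail:

Step 20. The lithiation may lose regiocontrol (metalation at C13 or C12 instead of C8). A [1,2]-shift may compete, or the facial or anti selectivity of the shift may be poor in this more heavily oxygenated ring. The fallback forms the same C7–C8 bond with an allylmetal instead of a sigmatropic shift and skips the macrocyclic ether. It sets out from hydroxy chloride 29, whose primary allylic alcohol is oxidised with MnO2 in CH2Cl2 to the (Z)-enal allylic chloride F1. Treatment with CrCl2 and LiI in THF/DMF at high dilution (intramolecular Nozaki–Hiyama allylation) generates an allylchromium at C13 that adds through its γ-carbon C7 to the C8 aldehyde in a chair transition state. This should give the anti homoallylic alcohol with the exocyclic C11=C13, and the fallback comes back to the route at 32.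

Step 15. Both metathesis partners are hindered (allylic acetal on one, 1,1-disubstitution on the other), so the catalyst may decompose before productive turnover, giving low conversion or erosion of the alkene geometry. The fallback makes the coupling intramolecular with a temporary ester tether and sets out from alcohol 21 (and from 23 for the tether). 23 is silylated with TESCl/imidazole to methyl 2-[(triethylsilyloxy)methyl]acrylate F2 and hydrolysed with Me3SnOH to 2-[(triethylsilyloxy)methyl]acrylic acid F3. F3 is esterified with the C5 hydroxyl of 21 (DCC, DMAP) to the acrylate ester F4. Ring-closing metathesis with second-generation Grubbs catalyst then gives the six-membered unsaturated lactone F5, in which the ring forces the carbonyl carbon (the future C12) cis to C6. iBu2AlH opens it to the C5,C12-diol F6, TBSOTf/2,6-lutidine gives the bis-TBS triethylsilyl ether F7, and PPTS in MeOH removes only the primary triethylsilyl group, coming back to the route at 26.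

Step 10. The (Z)-α-methyl enal may isomerise to the E enal during oxidation, on chromatography or on contact with the Lewis acid of step 12. The fallback never liberates the enal and sets out from butenolide 11. One equivalent of iBu2AlH at −78 °C gives the lactol F8, the ring-closed and geometrically locked form of the Z hydroxy enal. Alkoxyallylboration with excess borane 19, prepared as in step 12, followed by oxidative work-up should give the C2,C5-diol F9. Double silylation with TBSOTf/2,6-lutidine comes back to the route at 22.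

**Further compounds**

F1 | step 20 | (Z)-enal allylic chloride (C8 aldehyde; C13-Cl; 2,5-bis-OTBS; 6-OMOM; 12-OTBS) | O=C/C=C(/C)C[C@H](O[Si](C)(C)C(C)(C)C)/C=C(/C)[C@@H](O[Si](C)(C)C(C)(C)C)[C@H](OCOC)/C=C(\CO[Si](C)(C)C(C)(C)C)CCl
F2 | step 15 | methyl 2-[(triethylsilyloxy)methyl]acrylate | C=C(CO[Si](CC)(CC)CC)C(=O)OC
F3 | step 15 | 2-[(triethylsilyloxy)methyl]acrylic acid | C=C(CO[Si](CC)(CC)CC)C(=O)O
F4 | step 15 | C5 2-[(triethylsilyloxy)methyl]acrylate ester of 21 | COc1ccc(COC/C=C(/C)C[C@H](O[Si](C)(C)C(C)(C)C)/C=C(/C)[C@@H](OC(=O)C(=C)CO[Si](CC)(CC)CC)[C@H](OCOC)C=C)cc1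
F5 | step 15 | 5-(methoxymethoxy)-3-[(triethylsilyloxy)methyl]-5,6-dihydropyran-2-one carrying the C4-to-C8 chain at ring position 6 | COc1ccc(COC/C=C(/C)C[C@H](O[Si](C)(C)C(C)(C)C)/C=C(/C)[C@H]2OC(=O)C(CO[Si](CC)(CC)CC)=C[C@H]2OCOC)cc1
F6 | step 15 | C5,C12-diol with C13 triethylsilyl ether | COc1ccc(COC/C=C(/C)C[C@H](O[Si](C)(C)C(C)(C)C)/C=C(/C)[C@@H](O)[C@H](OCOC)/C=C(\CO)CO[Si](CC)(CC)CC)cc1
F7 | step 15 | 2,5,12-tris-O-TBS C13 triethylsilyl ether | COc1ccc(COC/C=C(/C)C[C@H](O[Si](C)(C)C(C)(C)C)/C=C(/C)[C@@H](O[Si](C)(C)C(C)(C)C)[C@H](OCOC)/C=C(\CO[Si](C)(C)C(C)(C)C)CO[Si](CC)(CC)CC)cc1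
F8 | step 10 | (5S)-5-[(2Z)-4-(4-methoxybenzyloxy)-2-methylbut-2-enyl]-3-methyl-2,5-dihydrofuran-2-ol (lactol; anomeric mixture) | COc1ccc(COC/C=C(/C)C[C@@H]2OC(O)C(C)=C2)cc1
F9 | step 10 | (3R,4R,5Z,7S,9Z)-3-(methoxymethoxy)-11-(4-methoxybenzyloxy)-5,9-dimethylundeca-1,5,9-triene-4,7-diol | COc1ccc(COC/C=C(/C)C[C@H](O)/C=C(/C)[C@@H](O)[C@H](OCOC)C=C)cc1
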